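The leftover came first: after 50.0 min, the north run, charged at 0.20 M, held 35.8% of its substrate in neither target nor isomer of the product A. Taken as first-order loss, that leaves 0.722% at 4.0 h in the flask, charged at 0.10 M, so the question at the end is how the converted charge is divided.

| flask | substrate | remark | time |
|---|---|---|---|
| north | 0.20 M | run made earlier |  |
| flask | 0.10 M |  | 4.0 h |

north run (percent of the substrate charged)

| time / min | target / % | isomer of the product A / % |
|---|---|---|
| 10.0 | 8.5 | 11.3 |
| 20.0 | 17.1 | 19.6 |
| 30.0 | 22.0 | 27.5 |
| 40.0 | 26.8 | 32.2 |
| 50.0 | 28.4 | 35.8 |

(each reading ± 1 percentage point)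

- the analysis behind the earlier runs scatters by 1 percentage point, standard deviation

1. share of target in target plus isomer of the product A at 1.0 min
2. share of target in target plus isomer of the product A at 4.0 h

I took f, the kinetic share, as target over target plus isomer of the product A at the last reading: 44.2%. If target stays once made, f is also the part of the charge it holds at 4.0 h. Yet between 40.0 min and 50.0 min target took just 30.8% of the new product. The two numbers do go together: target's step was 1.6 percentage points, and a difference of two readings scatters by 1.4 points. So target's readings show no fall, but they stop early, and the flask runs 4.80 times as long. My own reckoning put f at both 1.0 min and 4.0 h.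

The forecast gave 45% (41% to 49%) at 1.0 min and 44% (36% to 48%) at 4.0 h; of later interconversion it said: “The run shows no clear sign of that”.

The flask gave 48.2% at 1.0 min and 22.8% at 4.0 h.

    2 substrate → homo dimer A (k = 6.30 × 10⁻⁷ L mol⁻¹ s⁻¹)
    2 other conformer → homo dimer B (k = 9.30 × 10⁻⁵ L mol⁻¹ s⁻¹)
    substrate ⇌ other conformer, settled at all times (K = 2.50)
    other conformer → isomer of the product A (k = 3.00 × 10⁻⁴ s⁻¹)
    substrate → target (k = 7.00 × 10⁻⁴ s⁻¹)
    target ⇌ isomer of the product B (K = 7.60, k = 1.00 × 10⁻⁴ s⁻¹)
    target ⇌ isomer of the product A (K = 3.00, k = 2.00 × 10⁻⁵ s⁻¹)

At 0.459 h in the flask, target's forward half-life toward isomer of the product B was 1.9 h, shorter than the 9.6 h toward isomer of the product A. At 4.0 h the flask's target stood 28 points below f, with 29.6% as isomer of the product B. The neighbour charged with 0.40 M ended with target 29 points below f and 28.7% as isomer of the product B.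

All runs were generated by integration with constants of no real substance; noise was put on by code.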